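- A curve that goes flat with 46.2% of G unspent tempts one to read equilibrium, so I state my assumption: this grey flask stops because its enzyme E dies, which can't be proved from one curve.

| flask | G | E | remark | time |
|---|---|---|---|---|
| grey | 0.050 M | 31 µM | the very flask that is asked about, followed so far |  |
| flask | 0.050 M | 31 µM |  | 12 min |

grey run (percent of the G charged): time / min: D / % = 0.667: 32.6; 2.00: 49.8; 3.00: 52.3; 5.00: 53.5; 8.00: 53.8

(each reading ± 0.3 percentage points)

- midnight: at 12 min take out 90% of the D then present, then wait 12 min
- dusk: at 12 min add G, 50.0% of the amount charged, then wait 12 min
- dawn: change nothing and wait 12 min more
- noon: at 12 min add E, 50.0% of the amount charged, then wait 12 min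

- removed D is counted in
- the numbers in the tables scatter with a standard deviation of 0.3 percentage points
- additions bring no volume worth counting

1. D, in percent of the G first charged, at 12 min
2. the option that brings most further D ("none" if no option brings more than 2 percentage points) (midnight / dusk / dawn / noon / none)
3. D present, with what was taken out counted in, in percent of the G first charged, after dusk
4. D present, with what was taken out counted in, in percent of the G first charged, after noon

- I treat the approach to the plateau as a first-order lag: the gap to the last reading shrinks from 21 percentage points at 0.667 min to 4 points at 2.00 min, which gives a time constant of 0.799 min.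
- The 12 min mark is far longer than that time constant, at 15.0 of them, so I put D at 53.8% then and expect waiting, removing D and adding G to bring nothing.
- Next comes the lifetime yield of the enzyme, a total turnover number: D made per E charged before E dies, here 868.
- If that yield holds for the E added at noon, D reaches 80.7%.
- The weak link is that fresh E meets thinner G, so I reforge it: if the speed of E were proportional to G, each charge would remove a fixed fraction of G, and D would reach 68.6%.
- No reading places the flask between these two ends, so I commit to the middle, 74.6%, for noon.
- The forecast, which says the plateau “looks like a dead enzyme, not equilibrium”, gives 53.8% now, noon as best, 53.8% after dusk and 68.6% after noon; that last value is my low end, not my committed middle.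
- The simulated flask gives 53.4% now and noon as best, with a gain of 21 points, while dawn, dusk and midnight each bring 0 points; D stands at 53.4% after dusk and 74.8% after noon.

    G + E → D + E, rate k1*[G]*[E]/(1 + ([G]/Km1)) (9.79 mM, k = 2510 M⁻¹ s⁻¹)
    E → Z (k = 0.0221 s⁻¹)
    E + D → E + Q (k = 10.2 M⁻¹ s⁻¹)

- The grey flask ends as low as 53.4% mainly because of the denominator term in G of the step from G to D, which is enzyme saturation: a run without that term reaches 96.0% at 12 min. In the noon option the added E brings a net 691 D per E, less than the lifetime yield of 868 read from the grey run, and it starts on the 46.2% of G still free.
- In the neighbour flask with 1.9 × 10⁻⁵ M of E and G as charged, the lifetime yield gives 33.0% of the charged G as D; the computed result at 12 min is 33.9%.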